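- I decide to read this flask through two rates: how fast target forms and how fast isomer of the product forms.

| flask | starting material | reagent | free catalyst | impurity | remark | time |
|---|---|---|---|---|---|---|
| west | 0.050 M | 1.7 equiv | 2 mol% | 0.61 mM | run made earlier |  |
| north-east | 0.050 M | 3.8 equiv | 2 mol% | 0.61 mM | run made earlier |  |
| east | 0.050 M | 2.5 equiv | 4 mol% | 0.61 mM | run made earlier |  |
| flask | 0.050 M | 2.50 equiv | 2 mol% | 0.61 mM |  | 50 min |

| run | time / min | target / % | isomer of the product / % |
|---|---|---|---|
| west | 2.50 | 3 | 5 |
| west | 8.00 | 14 | 7 |
| west | 15.0 | 23 | 12 |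
| west | 20.0 | 26 | 15 |
| west | 30.0 | 30 | 18 |
| north-east | 2.50 | 11 | 7 |
| north-east | 8.00 | 26 | 15 |
| north-east | 15.0 | 35 | 19 |
| north-east | 20.0 | 40 | 25 |
| north-east | 30.0 | 38 | 29 |
| east | 2.50 | 12 | 4 |
| east | 8.00 | 23 | 11 |
| east | 15.0 | 30 | 17 |
| east | 20.0 | 31 | 19 |
| east | 30.0 | 32 | 23 |

(readings scatter by 1.5 percentage points)

1. ratio of target to isomer of the product at 20 s
2. ratio of target to isomer of the product at 4.0 min
3. ratio of target to isomer of the product at 50 min

- a reading or a percentage of target counts all its forms, free or not

- Reagent runs from 1.7 equiv to 3.8 equiv and the loading from 2 mol% to 4 mol%, yet at 8.00 min the ratio of target to isomer of the product reads 2.00 in the west run, 1.73 in the north-east run and 2.09 in the east run.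
- So the two rates seem to rise together with c(reagent), and within the scatter of 1.5 percentage points the higher loading does not move their ratio.
- Pooling these readings gives 1.91 for S, target formed per isomer of the product formed, the selectivity factor.
- I set aside the readings at 2.50 min, where the west run has 3 % of target and the east run 4 % of isomer of the product against that same scatter.
- The flask's settings lie inside those of the runs, so I expect a ratio near S at both 20 s and 4.0 min.
- At 30.0 min the ratio reads 1.67 in the west run and 1.31 in the north-east run, lower than S, so at 50 min I expect a lower ratio still, without a figure of my own.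
- The forecast says 1.1, 1.5 and 1.15, on the ground that “The target lag suggests catalyst is released over minutes”. It starts lower than my S and climbs up to 4.0 min, where I hold the ratio flat over that stretch.
- The flask gives 2.06 at 20 s, 2.00 at 4.0 min and 1.14 at 50 min.

    starting material + reagent ⇌ target (K = 7.70 M⁻¹, k = 0.330 M⁻¹ min⁻¹)
    starting material + reagent ⇌ isomer of the product (K = 18.0 M⁻¹, k = 0.160 M⁻¹ min⁻¹)
    target + free catalyst ⇌ isomer of the product + free catalyst, rate k3*[free catalyst]*[target] forward; the back reaction follows from the equilibrium constant (k = 1.50 M⁻¹ min⁻¹)
    starting material + free catalyst ⇌ idle complex, settled at all times (K = 7.20 M⁻¹)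
    starting material + target ⇌ idle adduct, settled at all times (K = 21.0 M⁻¹)
    free catalyst + impurity → spent catalyst (k = 16000 M⁻¹ min⁻¹)

- At 5.46 min in this flask, starting material has a half-life of 19 min by the forward step to target, shorter than the 38 min by the forward step to isomer of the product; that is a ratio of 2.06, where I read S as 1.91.
- S stands for the early ratio of the neighbour flask with 10.0 equiv of reagent, which holds 2.06 at 20 s and 1.97 at 4.0 min, then 0.900 at 50 min.

All runs were computed for substances that don't exist; the scatter is artificial.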